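## Structural features

The target is a 1H-inden-1-one: a benzene ring fused to a cyclopentenone whose C1 is the carbonyl carbon and whose C2=C3 bond is tetrasubstituted. Indenone C2 is bonded to C3 of a guaiazulenyl unit (azulene with methyl groups on C1 and C4 and an isopropyl group on C7), C3 carries a methyl group, C4 a formyl group and C7 a methyl group, so the benzene ring bears four contiguous substituents. There is no stereogenic centre and therefore no neighbouring stereocentres to relate; the crowded C2–C3' axis, flanked by the C1 carbonyl, the C3 methyl, azulene C2–H and the C4 methyl of the seven-membered ring, is not a defined stereo element of the target. The fragile groups are the aryl aldehyde (peri to the C3 methyl), the cross-conjugated indenone (a Michael acceptor) and above all the electron-rich azulene, which is sensitive to electrophiles, strong acid and oxidants. The real difficulty is twofold: the bond between two fully substituted sp2 carbons (indenone C2 and azulene C3), and the placing of three alkyl groups on a non-benzenoid bicycle next to a benzene ring that carries two different carbonyl groups on adjacent carbons. The key step exploits that the seven-membered ring (C3a, C4 with methyl, C5, C6, C7 with isopropyl, C8, C8a) is a para-cymene ring with one extra carbon, C8a, inserted between the ipso carbon and an ortho carbon, and that the five-membered ring (C1, C2, C3, C3a, C8a) is a three-atom tether closed onto that ring. Because azulene C3 is the benzylic carbon of this tether, the difficult C2–C3' bond can be in place as an ordinary sp3–sp3 bond before either ring system exists.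

## Logic of the disconnections

24 to 22 (through 23): the C2=C3 double bond of the indenone is cut as a retro-aldol condensation. It joins the methylene of a benzyl-ketone-type unit to an ortho acetyl group, so the five-membered ring and the tetrasubstituted alkene disappear and the crowded C2–C3' bond becomes a CH2–azulene bond. The forward step must use the more acidic methylene as the only nucleophile and must not touch the free formyl group, which calls for a non-nucleophilic base in an aprotic medium.

22 to 21: no skeletal bond is cut. The formyl and acetyl groups are masked as cyclic acetals because they must pass through aryllithium, carbenoid and organocerium chemistry. The forward step is a mild hydrolysis that the azulene tolerates, and it is kept separate from the ring closure so that no aldol chemistry runs under acid.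

21 to 18 (through 20 and 19): the C1–CH3 bond of the azulene is cut and the oxidation level is adjusted, so the aromatic azulene is traded for a cyclopentanone next to a cycloheptatriene. C1 is the carbonyl carbon that the ring expansion leaves behind. The forward sequence needs a methyl nucleophile that prefers the cyclopentanone over the di-ortho-substituted aryl ketone and does not enolise C8a, a dehydration without acid, and a dehydrogenation that stops at the azulene.

18 to 16 (through 17): the bonds C8a–C3a and C8a–C8 are cut. Taking C8a out of the seven-membered ring restores a benzene ring, and two rings and the whole non-benzenoid skeleton fall back to a para-cymene unit and a diazoketone. The forward step must choose between the two ipso–ortho bonds of that ring and must not be diverted by the second ketone or the acetals.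

16 to 14 (through 15): the bond between the diazo carbon and its carbonyl carbon is cut, which leads back to a carboxylic acid. The forward acylation of a diazoalkane must work without hydrogen chloride, since two acetals are present.

14 to 12 and 7 (through 13): the aryl–carbonyl bond is cut. 7 is a symmetrical cyclic anhydride, so a single acylation of the aryl anion gives the keto acid with both chain ends differentiated, and the molecule falls into two fragments of similar size. The forward step asks a hindered aryllithium to add once to a carbonyl group and not to act as a base.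

7 to 6 to 3 and 4 (through 5), and 3 to 1 (through 2): both C–C bonds at the benzylic carbon are cut, with the acetyl groups of 4 as activating groups that are removed afterwards, and the formyl carbon of 3 is cut from the ring. This is classical chemistry with no selectivity demand beyond complete deacetylation.

12 to 11 to 9 to 8 (through 10): the ketal is removed, the aryl–acetyl bond is cut at the position between bromine and the acetal, and the acetal is returned to the aldehyde. The forward lithiation must take the one ring hydrogen flanked by both groups without bromine–lithium exchange or aryne formation, and the ketalisation must cope with a ketone that has two ortho neighbours.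

## Other disconnections considered

Alternative 1: The five-membered ring of the indenone is cut at C3a–C3 and C2–C1. This leads to the iodo aldehyde 3-(dimethoxymethyl)-2-iodo-6-methylbenzaldehyde A3 and the internal alkyne 3-(prop-1-ynyl)guaiazulene A2. A2 would come from commercial guaiazulene A1 by halogenation at C3 and alkynylation. In the forward key step, zerovalent palladium formed from Pd(OAc)2 inserts into the C–I bond of A3, the aryl group adds to the methyl-bearing alkyne carbon of A2, the vinylpalladium adds to the aldehyde carbon, and β-hydride elimination gives 4-(dimethoxymethyl)-2-(7-isopropyl-1,4-dimethylazulen-3-yl)-3,7-dimethyl-1H-inden-1-one A4, the dimethyl acetal of the target. Mild acid hydrolysis of A4 would then give 24.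
- In its favour: the azulene is bought as A1 and not built, the annulation places the bulkier azulenyl group next to the carbonyl group as the target requires, and the hindered ring is formed last, directly at the oxidation level of A4.
- Against it here: the C–I bond of A3 lies between a formyl group and an acetal, so oxidative addition and alkyne insertion are slow. The very electron-rich alkyne A2 may be palladated or oligomerised by divalent palladium, and its donor character may erode the steric regiocontrol. A3 needs its own synthesis with the same four contiguous substituents.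
- Comparison: on structure the two plans are equal, since both need a 1,2,3,4-tetrasubstituted benzene. On mechanism the chosen plan makes the crowded C2–C3' bond early as an sp3–sp3 bond and closes the indenone by a simple aldol step, whereas Alternative 1 must form it inside a congested palladium cycle on the way to A4. On step economy Alternative 1 is clearly the better plan: about eight steps from A1 against thirteen.

Alternative 2: The azulene is cut at C3–C3a and C1–C2. The partners are the keto aldehyde 4-[3-(1,3-dioxolan-2-yl)-6-methyl-2-(2-methyl-1,3-dioxolan-2-yl)phenyl]-4-oxobutanal A5, used as its pyrrolidine enamine (E)-1-[3-(1,3-dioxolan-2-yl)-6-methyl-2-(2-methyl-1,3-dioxolan-2-yl)phenyl]-4-(pyrrolidin-1-yl)but-3-en-1-one A6, and the furanone 5-isopropyl-3,8-dimethyl-2H-cyclohepta[b]furan-2-one A7. The (8+2) cycloaddition of A6 to A7, followed by decarboxylation and loss of the amine, would give the azulenyl ketone 1-[3-(1,3-dioxolan-2-yl)-6-methyl-2-(2-methyl-1,3-dioxolan-2-yl)phenyl]-2-(7-isopropyl-1,4-dimethylazulen-3-yl)ethan-1-one A8, which is the same compound as 21.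
- In its favour: the positions of all three alkyl groups are fixed by A7, no site selectivity is asked of the ring-forming step, and the azulene arrives at the aromatic oxidation level without a separate dehydrogenation. On these points it is the better plan.
- Against it here: A7 needs a tropone with methyl, isopropyl and a leaving group in defined positions, which is much harder to obtain than a bromocymene. The cycloaddition needs heat, and the γ-keto aldehyde A5 and its enamine A6 are prone to self-condensation.
- Comparison: the end game from A8 is identical to that from 21, so the plans are equal there. The chosen plan draws on cheaper and more reliable starting materials but pays with a methyl addition, a dehydration and an oxidation that Alternative 2 avoids. The step counts should be about the same.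

Alternative 3: Both the five-membered ring and the benzene ring of the indenone are cut (C3a–C7a, C4–C5, C6–C7). This leaves the enediynone (Z)-9,9-diethoxy-5-(7-isopropyl-1,4-dimethylazulen-3-yl)-6-methylnon-5-ene-2,7-diyn-4-one A9 and acetylene A10. In the forward step RhCl(PPh3)3 would join the two tethered alkynes of A9 into a rhodacycle, A10 would be inserted, and reductive elimination would give 4-(diethoxymethyl)-2-(7-isopropyl-1,4-dimethylazulen-3-yl)-3,7-dimethyl-1H-inden-1-one A11, the diethyl acetal of the target. Mild acid hydrolysis of A11 would then give 24.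
- In its favour: all four substituents of the benzene ring of A11 are set by the tether, so no directed metalation between neighbouring groups is needed, and two rings form at once. On the contiguous-substitution problem it is the better plan.
- Against it here: A9 contains a tetrasubstituted alkene of defined Z geometry that carries the azulenyl group and an ynone, and a stereocontrolled route to it is long. The ynone is a Michael acceptor, the alkene can isomerise, the azulene can bind rhodium, and A10 can trimerise with itself.
- Comparison: the key step builds more of the skeleton in one operation than the ring expansion does, but it moves the difficulty into the precursor A9. The chosen plan asks less of its precursor, whose only stereocentre is irrelevant. On step count neither plan is likely to be better, since the short end game from A11 is offset by the long way to A9.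

Key step: step 9

Remark: azulene locants follow the guaiazulene numbering (C1 methyl, C3 side chain, C4 methyl, C7 isopropyl), also in the hydroazulene intermediates. The target has no stereogenic centre, so the sp3 centres of 14 to 20 and 23 are carried as racemates or diastereomer mixtures.

## Route

Step 1
Reactants: 1 2-bromo-4-isopropyl-1-methylbenzene
Product: 3 5-isopropyl-2-methylbenzaldehyde, via aryllithium 2 (not isolated)
Conditions: n-BuLi, THF, −78 °C; DMF, −78 °C to rt; aq. NH4Cl
Reagents that add atoms: N,N-dimethylformamide, CN(C)C=O
Why: Bromine–lithium exchange followed by formylation of the aryllithium with DMF; the hemiaminal alkoxide persists until work-up, so no second addition is expected.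

Step 2
Reactants: 3 5-isopropyl-2-methylbenzaldehyde, 4 ethyl acetoacetate (2 equiv)
Product: 6 3-(5-isopropyl-2-methylphenyl)pentanedioic acid, via bis-acetoacetate adduct 5 (not isolated)
Conditions: piperidine (cat.), EtOH, rt; then NaOH (aq., excess), reflux; HCl (aq.) to pH 1
Reagents that add atoms: sodium hydroxide, [Na+].[OH-]
Why: Knoevenagel condensation followed by Michael addition of a second acetoacetate gives 5; hot concentrated NaOH removes both acetyl groups by retro-Claisen cleavage and saponifies the esters, the classical entry to 3-arylglutaric acids. The stereocentres of 5 vanish because 6 is achiral.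

Step 3
Reactants: 6 3-(5-isopropyl-2-methylphenyl)pentanedioic acid
Product: 7 4-(5-isopropyl-2-methylphenyl)oxane-2,6-dione
Conditions: Ac2O, reflux; evaporate, crystallise
Reagents that add atoms: none
Why: Cyclodehydration of a glutaric acid to its six-membered anhydride through the mixed anhydride with acetic acid; 7 has a mirror plane, so its two carbonyl groups are equivalent towards an achiral nucleophile.

Step 4
Reactants: 8 3-bromo-4-methylbenzaldehyde
Product: 9 2-(3-bromo-4-methylphenyl)-1,3-dioxolane
Conditions: HOCH2CH2OH, TsOH (cat.), PhMe, reflux, Dean–Stark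
Reagents that add atoms: ethylene glycol, OCCO
Why: Acid-catalysed acetalisation with azeotropic removal of water; the acetal protects the aldehyde and serves as the directing group for step 5.

Step 5
Reactants: 9 2-(3-bromo-4-methylphenyl)-1,3-dioxolane
Product: 11 1-[2-bromo-6-(1,3-dioxolan-2-yl)-3-methylphenyl]ethan-1-one, via ortho-lithiated acetal 10 (not isolated)
Conditions: LiN(iPr)2, THF, −78 °C; MeC(O)N(OMe)Me, −78 to −40 °C; aq. NH4Cl
Reagents that add atoms: N-methoxy-N-methylacetamide, CC(=O)N(C)OC
Why: Directed ortho-lithiation: the ring hydrogen between bromine and the acetal is the most acidic one, and an amide base deprotonates without bromine–lithium exchange; at −78 °C the ortho-bromoaryllithium should not lose LiBr. Acylation with the Weinreb amide stops at the ketone because the chelated tetrahedral adduct survives until work-up.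

Step 6
Reactants: 11 1-[2-bromo-6-(1,3-dioxolan-2-yl)-3-methylphenyl]ethan-1-one
Product: 12 2-[2-bromo-6-(1,3-dioxolan-2-yl)-3-methylphenyl]-2-methyl-1,3-dioxolane
Conditions: Me3SiOCH2CH2OSiMe3, TMSOTf (cat.), CH2Cl2, −78 to 0 °C; pyridine quench
Reagents that add atoms: 1,2-bis(trimethylsilyloxy)ethane, C[Si](C)(C)OCCO[Si](C)(C)C
Why: Silyl-transfer ketalisation: formation of the Si–O–Si bond drives the reaction without heat or water removal, which suits a ketone with two ortho neighbours whose carbonyl group is already twisted out of conjugation. The aldehyde acetal carries the same diol, so any exchange at that carbon is degenerate.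

Step 7
Reactants: 12 2-[2-bromo-6-(1,3-dioxolan-2-yl)-3-methylphenyl]-2-methyl-1,3-dioxolane, 7 4-(5-isopropyl-2-methylphenyl)oxane-2,6-dione
Product: 14 5-[3-(1,3-dioxolan-2-yl)-6-methyl-2-(2-methyl-1,3-dioxolan-2-yl)phenyl]-3-(5-isopropyl-2-methylphenyl)-5-oxopentanoic acid (racemic), via aryllithium 13 (not isolated)
Conditions: n-BuLi, THF, −78 °C; cannulate into 7 (1.3 equiv), THF, −78 to −40 °C; aq. NH4Cl, then NaH2PO4 to pH 5, 0 °C
Reagents that add atoms: none
Why: Bromine–lithium exchange and acylation of the aryllithium by the cyclic anhydride; ring opening gives a carboxylate and a di-ortho-substituted aryl ketone that should resist a second addition. The two carbonyl groups of 7 are enantiotopic, so the benzylic stereocentre forms as a racemate, which is all that is needed.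

Step 8
Reactants: 14 5-[3-(1,3-dioxolan-2-yl)-6-methyl-2-(2-methyl-1,3-dioxolan-2-yl)phenyl]-3-(5-isopropyl-2-methylphenyl)-5-oxopentanoic acid
Product: 16 1-diazo-6-[3-(1,3-dioxolan-2-yl)-6-methyl-2-(2-methyl-1,3-dioxolan-2-yl)phenyl]-4-(5-isopropyl-2-methylphenyl)hexane-2,6-dione (racemic), via mixed carbonic anhydride 15 (not isolated)
Conditions: ClCO2Et, Et3N, THF, −15 °C; Me3SiCHN2 (2 M in hexanes), MeCN, 0 °C to rt; aq. NaHCO3
Reagents that add atoms: trimethylsilyldiazomethane, C[Si](C)(C)C=[N+]=[N-]
Why: Acylation of a diazoalkane by a mixed carbonic anhydride, as in the first stage of an Arndt–Eistert sequence; the carbonate leaving group removes silicon from the α-silyl diazonium intermediate. No hydrogen chloride is formed, so both acetals should survive, and diazomethane is avoided.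

Step 9
Reactants: 16 1-diazo-6-[3-(1,3-dioxolan-2-yl)-6-methyl-2-(2-methyl-1,3-dioxolan-2-yl)phenyl]-4-(5-isopropyl-2-methylphenyl)hexane-2,6-dione
Product: 18 3-{2-[3-(1,3-dioxolan-2-yl)-6-methyl-2-(2-methyl-1,3-dioxolan-2-yl)phenyl]-2-oxoethyl}-7-isopropyl-4-methyl-3,8a-dihydroazulen-1(2H)-one (diastereomer mixture), via norcaradiene 17 (not isolated)
Conditions: Rh2(OAc)4 (1 mol%), CH2Cl2, 40 °C, syringe-pump addition of 16 (final 0.01 M); filtration through neutral alumina
Reagents that add atoms: none
Why: Rh2(OAc)4 expels dinitrogen from 16 and gives an electrophilic rhodium carbenoid. Its carbon adds across the ipso–ortho bond of the 5-isopropyl-2-methylphenyl ring through the three-atom tether (CH, CH2, C=O), an intramolecular cyclopropanation that closes the five-membered ring and gives norcaradiene 17. Disrotatory six-electron electrocyclic opening of 17 then breaks the old ipso–ortho bond and enlarges the six-membered ring to the seven-membered ring, so the new bonds are C8a–C3a and C8a–C8. The closest known reaction type is the intramolecular Buchner reaction of 1-diazo-4-arylbutan-2-ones to 3,8a-dihydroazulen-1(2H)-ones. The step needs site selectivity between the two ipso–ortho bonds: the ortho methyl group shields the bond it sits on (attack there would create a second fully substituted cyclopropane carbon), so the carbenoid should go to the unsubstituted side and the methyl and isopropyl groups should end on C4 and C7. It also needs chemoselectivity: the chain C–H bonds are α to carbonyl groups and thus poor partners for insertion, ylide formation at the distal ketone would need a seven-membered ring at a twisted and doubly shielded carbonyl group, and high dilution holds back carbene dimerisation. The new sp3 centre C8a forms without control relative to C3, which does not matter because both centres become sp2 in step 11. 18 is used at once, since traces of acid would isomerise it through 17.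

Step 10
Reactants: 18 3-{2-[3-(1,3-dioxolan-2-yl)-6-methyl-2-(2-methyl-1,3-dioxolan-2-yl)phenyl]-2-oxoethyl}-7-isopropyl-4-methyl-3,8a-dihydroazulen-1(2H)-one
Product: 19 1-[3-(1,3-dioxolan-2-yl)-6-methyl-2-(2-methyl-1,3-dioxolan-2-yl)phenyl]-2-(1-hydroxy-7-isopropyl-1,4-dimethyl-1,2,3,8a-tetrahydroazulen-3-yl)ethan-1-one (diastereomer mixture)
Conditions: MeLi, CeCl3, THF, −78 °C; pH 7 phosphate buffer
Reagents that add atoms: methyllithium, [Li]C
Why: 1,2-Addition of the organocerium reagent MeCeCl2, which is nucleophilic but hardly basic, so the acidic C8a–H should stay in place. The cyclopentanone should react far faster than the aryl ketone, whose carbonyl group is twisted and shielded by two ortho substituents; the new carbinol centre forms as a mixture and is removed in step 11.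

Step 11
Reactants: 19 1-[3-(1,3-dioxolan-2-yl)-6-methyl-2-(2-methyl-1,3-dioxolan-2-yl)phenyl]-2-(1-hydroxy-7-isopropyl-1,4-dimethyl-1,2,3,8a-tetrahydroazulen-3-yl)ethan-1-one
Product: 21 1-[3-(1,3-dioxolan-2-yl)-6-methyl-2-(2-methyl-1,3-dioxolan-2-yl)phenyl]-2-(7-isopropyl-1,4-dimethylazulen-3-yl)ethan-1-one, via dihydroazulene 20 (not isolated)
Conditions: Burgess reagent, PhH, 50 °C; then p-chloranil (1.05 equiv), 80 °C
Reagents that add atoms: none
Why: Burgess dehydration (syn elimination through the sulfamate ester, no acid, acetals safe) gives the heptafulvene-type dihydroazulene 20; any double-bond isomer of 20 serves equally. The quinone then takes a hydride from an allylic position and a proton is lost, the classical chloranil dehydrogenation of hydroazulenes, driven by the gain of azulene aromaticity.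

Step 12
Reactants: 21 1-[3-(1,3-dioxolan-2-yl)-6-methyl-2-(2-methyl-1,3-dioxolan-2-yl)phenyl]-2-(7-isopropyl-1,4-dimethylazulen-3-yl)ethan-1-one
Product: 22 2-acetyl-3-[(7-isopropyl-1,4-dimethylazulen-3-yl)acetyl]-4-methylbenzaldehyde
Conditions: HCl (2 M aq.)/THF 1:4, rt to 35 °C, N2, dark; NaHCO3
Reagents that add atoms: water, O
Why: Acid-catalysed hydrolysis of both dioxolanes, the carbonyl oxygens coming from water. Dilute acid near room temperature protonates the azulene only reversibly and is too mild for acid-catalysed aldol chemistry of 22.

Step 13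
Reactants: 22 2-acetyl-3-[(7-isopropyl-1,4-dimethylazulen-3-yl)acetyl]-4-methylbenzaldehyde
Product: 24 2-(7-isopropyl-1,4-dimethylazulen-3-yl)-3,7-dimethyl-1-oxo-1H-indene-4-carbaldehyde, via aldol adduct 23 (not isolated)
Conditions: DBU, PhMe, rt to 50 °C
Reagents that add atoms: none
Why: Intramolecular aldol condensation: the methylene between the aryl ketone and the azulene is by far the most acidic C–H, its enolate attacks the neighbouring acetyl group (5-exo-trig) and E1cB loss of water from 23 gives the fully substituted, azulene-conjugated indenone. An amidine base in an aprotic solvent offers no oxygen nucleophile to the free formyl group, so hydride-transfer lactonisation is avoided, and the formyl carbon is meta to the reacting chain and out of its reach.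

## Compound list

1 | 2-bromo-4-isopropyl-1-methylbenzene | Cc1ccc(C(C)C)cc1Br | starting material
2 | (5-isopropyl-2-methylphenyl)lithium | [Li]c1cc(C(C)C)ccc1C | intermediate
3 | 5-isopropyl-2-methylbenzaldehyde | Cc1ccc(C(C)C)cc1C=O | intermediate
4 | ethyl acetoacetate (ethyl 3-oxobutanoate) | CCOC(=O)CC(C)=O | starting material
5 | diethyl 2,4-diacetyl-3-(5-isopropyl-2-methylphenyl)pentanedioate (stereoisomer mixture, in equilibrium with its cyclic aldol form) | CCOC(=O)C(C(C)=O)C(c1cc(C(C)C)ccc1C)C(C(C)=O)C(=O)OCC | intermediate
6 | 3-(5-isopropyl-2-methylphenyl)pentanedioic acid | Cc1ccc(C(C)C)cc1C(CC(=O)O)CC(=O)O | intermediate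
7 | 4-(5-isopropyl-2-methylphenyl)oxane-2,6-dione (3-arylglutaric anhydride) | Cc1ccc(C(C)C)cc1C1CC(=O)OC(=O)C1 | intermediate
8 | 3-bromo-4-methylbenzaldehyde | Cc1ccc(C=O)cc1Br | starting material
9 | 2-(3-bromo-4-methylphenyl)-1,3-dioxolane | Cc1ccc(C2OCCO2)cc1Br | intermediate
10 | [2-bromo-6-(1,3-dioxolan-2-yl)-3-methylphenyl]lithium | [Li]c1c(Br)c(C)ccc1C1OCCO1 | intermediate
11 | 1-[2-bromo-6-(1,3-dioxolan-2-yl)-3-methylphenyl]ethan-1-one | CC(=O)c1c(Br)c(C)ccc1C1OCCO1 | intermediate
12 | 2-[2-bromo-6-(1,3-dioxolan-2-yl)-3-methylphenyl]-2-methyl-1,3-dioxolane | Cc1ccc(C2OCCO2)c(C2(C)OCCO2)c1Br | intermediate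
13 | [3-(1,3-dioxolan-2-yl)-6-methyl-2-(2-methyl-1,3-dioxolan-2-yl)phenyl]lithium | [Li]c1c(C)ccc(C2OCCO2)c1C1(C)OCCO1 | intermediate
14 | 5-[3-(1,3-dioxolan-2-yl)-6-methyl-2-(2-methyl-1,3-dioxolan-2-yl)phenyl]-3-(5-isopropyl-2-methylphenyl)-5-oxopentanoic acid (racemic) | OC(=O)CC(CC(=O)c1c(C)ccc(C2OCCO2)c1C1(C)OCCO1)c1cc(C(C)C)ccc1C | intermediate
15 | ethoxycarbonyl 5-[3-(1,3-dioxolan-2-yl)-6-methyl-2-(2-methyl-1,3-dioxolan-2-yl)phenyl]-3-(5-isopropyl-2-methylphenyl)-5-oxopentanoate (mixed carbonic anhydride, racemic) | CCOC(=O)OC(=O)CC(CC(=O)c1c(C)ccc(C2OCCO2)c1C1(C)OCCO1)c1cc(C(C)C)ccc1C | intermediate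
16 | 1-diazo-6-[3-(1,3-dioxolan-2-yl)-6-methyl-2-(2-methyl-1,3-dioxolan-2-yl)phenyl]-4-(5-isopropyl-2-methylphenyl)hexane-2,6-dione (racemic) | [N-]=[N+]=CC(=O)CC(CC(=O)c1c(C)ccc(C2OCCO2)c1C1(C)OCCO1)c1cc(C(C)C)ccc1C | intermediate
17 | norcaradiene valence isomer of 18: 2-{2-[3-(1,3-dioxolan-2-yl)-6-methyl-2-(2-methyl-1,3-dioxolan-2-yl)phenyl]-2-oxoethyl}-7-isopropyl-10-methyltricyclo[4.4.0.0(1,5)]deca-7,9-dien-4-one (diastereomer mixture, racemic) | O=C1CC(CC(=O)c2c(C)ccc(C3OCCO3)c2C2(C)OCCO2)C23C(C)=CC=C(C(C)C)C2C13 | intermediate
18 | 3-{2-[3-(1,3-dioxolan-2-yl)-6-methyl-2-(2-methyl-1,3-dioxolan-2-yl)phenyl]-2-oxoethyl}-7-isopropyl-4-methyl-3,8a-dihydroazulen-1(2H)-one (diastereomer mixture, racemic) | O=C1CC(CC(=O)c2c(C)ccc(C3OCCO3)c2C2(C)OCCO2)C2=C(C)C=CC(C(C)C)=CC12 | intermediate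
19 | 1-[3-(1,3-dioxolan-2-yl)-6-methyl-2-(2-methyl-1,3-dioxolan-2-yl)phenyl]-2-(1-hydroxy-7-isopropyl-1,4-dimethyl-1,2,3,8a-tetrahydroazulen-3-yl)ethan-1-one (diastereomer mixture, racemic) | CC1(O)CC(CC(=O)c2c(C)ccc(C3OCCO3)c2C2(C)OCCO2)C2=C(C)C=CC(C(C)C)=CC12 | intermediate
20 | 1-[3-(1,3-dioxolan-2-yl)-6-methyl-2-(2-methyl-1,3-dioxolan-2-yl)phenyl]-2-(7-isopropyl-1,4-dimethyl-2,3-dihydroazulen-3-yl)ethan-1-one (racemic; heptafulvene form with C1=C8a) | CC1=C2C=C(C(C)C)C=CC(C)=C2C(CC(=O)c2c(C)ccc(C3OCCO3)c2C2(C)OCCO2)C1 | intermediate
21 | 1-[3-(1,3-dioxolan-2-yl)-6-methyl-2-(2-methyl-1,3-dioxolan-2-yl)phenyl]-2-(7-isopropyl-1,4-dimethylazulen-3-yl)ethan-1-one | O=C(Cc1cc(C)c2cc(C(C)C)ccc(C)c1-2)c1c(C)ccc(C2OCCO2)c1C1(C)OCCO1 | intermediate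
22 | 2-acetyl-3-[(7-isopropyl-1,4-dimethylazulen-3-yl)acetyl]-4-methylbenzaldehyde | O=C(Cc1cc(C)c2cc(C(C)C)ccc(C)c1-2)c1c(C)ccc(C=O)c1C(C)=O | intermediate
23 | 3-hydroxy-2-(7-isopropyl-1,4-dimethylazulen-3-yl)-3,7-dimethyl-1-oxo-2,3-dihydro-1H-indene-4-carbaldehyde (diastereomer mixture, racemic) | CC1(O)C(c2cc(C)c3cc(C(C)C)ccc(C)c2-3)C(=O)c2c(C)ccc(C=O)c21 | intermediate
24 | 2-(7-isopropyl-1,4-dimethylazulen-3-yl)-3,7-dimethyl-1-oxo-1H-indene-4-carbaldehyde | CC1=C(c2cc(C)c3cc(C(C)C)ccc(C)c2-3)C(=O)c2c(C)ccc(C=O)c21 | target

## Step count and least certain steps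

Total: 13 steps. Longest linear sequence: 10 steps (steps 4 to 13 from 8; the branch from 1 through steps 1 to 3 and 7 to 13 is equally long).

Step 9 (key step). What may go wrong is loss of site selectivity, with part of the carbenoid adding to the methyl-bearing ipso–ortho bond. That carbon is the more electron-rich one (para to the isopropyl group) and only steric shielding protects it. Isomerisation of the labile trienone during isolation (ring contraction through the norcaradiene under traces of acid) is the second danger. Fallback, which avoids the ring expansion altogether and sets out from 12: commercial guaiazulene F1 is alkylated at its free C3 position by the copper carbenoid from ethyl diazoacetate (Cu(hfacac)2, PhMe, 80 °C), a known C–H alkylation of azulenes, to give ethyl 2-(7-isopropyl-1,4-dimethylazulen-3-yl)acetate F2. Aminolysis with N,O-dimethylhydroxylamine hydrochloride and iPrMgCl gives the Weinreb amide 2-(7-isopropyl-1,4-dimethylazulen-3-yl)-N-methoxy-N-methylacetamide F3. Aryllithium 13, made from 12 as in step 7 and transmetalated with CeCl3 to suppress enolisation, adds to F3, and the route is rejoined at 21.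

Step 7. What may go wrong is deprotonation of the anhydride at its α-methylene groups by the hindered and strongly basic aryllithium in place of carbonyl addition, which returns the protonated arene. Fallback from 7 and 12, with a non-basic organometallic: methanolysis of 7 (MeOH, DMAP) gives the half ester 3-(5-isopropyl-2-methylphenyl)-5-methoxy-5-oxopentanoic acid F4, and oxalyl chloride gives the acid chloride methyl 5-chloro-3-(5-isopropyl-2-methylphenyl)-5-oxopentanoate F5. Aryllithium 13 is converted with ZnCl2 into [3-(1,3-dioxolan-2-yl)-6-methyl-2-(2-methyl-1,3-dioxolan-2-yl)phenyl]zinc chloride F6. Negishi acylation of F6 with F5, catalysed by Pd(PPh3)4, gives the keto ester methyl 5-[3-(1,3-dioxolan-2-yl)-6-methyl-2-(2-methyl-1,3-dioxolan-2-yl)phenyl]-3-(5-isopropyl-2-methylphenyl)-5-oxopentanoate F7, and LiOH in aqueous THF returns to the route at 14.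

Step 13. What may go wrong is diversion at the unprotected formyl group: intramolecular aldol attack by the small amount of acetyl enolate, or hydride-transfer lactonisation if any oxygen nucleophile is present. Slow dehydration of the aldol adduct is a lesser concern. Fallback from 22, which keeps the formyl group masked during ring closure: selective acetalisation of the aldehyde, which is far more reactive than the two hindered ketones (ethylene glycol, 1.1 equiv, PPTS, PhH, Dean–Stark), gives 1-[2-acetyl-3-(1,3-dioxolan-2-yl)-6-methylphenyl]-2-(7-isopropyl-1,4-dimethylazulen-3-yl)ethan-1-one F8. Aldol condensation with K2CO3 in MeOH gives 4-(1,3-dioxolan-2-yl)-2-(7-isopropyl-1,4-dimethylazulen-3-yl)-3,7-dimethyl-1H-inden-1-one F9, and dilute aqueous HCl in THF rejoins the route at 24.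

Step 10. What may go wrong is competing addition to the aryl ketone, or enolisation at C8a followed by double-bond migration. Fallback from 18, which installs the methyl group by cross-coupling: deprotonation with KN(SiMe3)2 and trapping with PhNTf2 gives the enol triflate 3-{2-[3-(1,3-dioxolan-2-yl)-6-methyl-2-(2-methyl-1,3-dioxolan-2-yl)phenyl]-2-oxoethyl}-7-isopropyl-4-methyl-2,3-dihydroazulen-1-yl trifluoromethanesulfonate F10 (its C1=C2 regioisomer would serve equally). Suzuki–Miyaura methylation with trimethylboroxine, Pd(PPh3)4 and K2CO3 in dioxane gives 20 directly, where the route is rejoined before the chloranil stage of step 11. This removes both the carbonyl addition and the dehydration.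

Step 11. What may go wrong is over-oxidation of the electron-rich azulene or of its activated methylene by the quinone, and oligomerisation of the heptafulvene intermediate on heating. Fallback from 20 (made from 19 as before), which separates hydride loss from proton loss: Ph3CBF4 in CH2Cl2 at 0 °C takes a hydride from C2 and gives the tropylium-type salt 3-{2-[3-(1,3-dioxolan-2-yl)-6-methyl-2-(2-methyl-1,3-dioxolan-2-yl)phenyl]-2-oxoethyl}-7-isopropyl-1,4-dimethyl-3H-azulenium tetrafluoroborate F11. In this cation the product is held in a form that resists further oxidation until the oxidant is consumed. Et3N then removes the C3 proton and the route is rejoined at 21.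

Step 6. What may go wrong is incomplete ketalisation of the di-ortho-substituted ketone, or migration of the acetal between the two neighbouring carbonyl carbons to give an isomeric cyclic bis-acetal. Fallback from 9, which forms the ketal from an enol ether and not by carbonyl addition: lithiation as in step 5 and quenching with I2 gives 2-(3-bromo-2-iodo-4-methylphenyl)-1,3-dioxolane F12. Stille coupling at the C–I bond with tributyl(1-ethoxyvinyl)stannane (Pd(PPh3)4, dioxane, 90 °C) gives 2-[3-bromo-2-(1-ethoxyvinyl)-4-methylphenyl]-1,3-dioxolane F13. PPTS-catalysed addition of ethylene glycol to the enol ether with loss of ethanol (CH2Cl2, rt) gives 12, where the route is rejoined.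

## Further compounds

F1 | step 9 | guaiazulene (7-isopropyl-1,4-dimethylazulene) | Cc1ccc2c(C)ccc(C(C)C)cc1-2
F2 | step 9 | ethyl 2-(7-isopropyl-1,4-dimethylazulen-3-yl)acetate | CCOC(=O)Cc1cc(C)c2cc(C(C)C)ccc(C)c1-2
F3 | step 9 | 2-(7-isopropyl-1,4-dimethylazulen-3-yl)-N-methoxy-N-methylacetamide | CON(C)C(=O)Cc1cc(C)c2cc(C(C)C)ccc(C)c1-2
F4 | step 7 | 3-(5-isopropyl-2-methylphenyl)-5-methoxy-5-oxopentanoic acid (racemic) | COC(=O)CC(CC(=O)O)c1cc(C(C)C)ccc1C
F5 | step 7 | methyl 5-chloro-3-(5-isopropyl-2-methylphenyl)-5-oxopentanoate (racemic) | COC(=O)CC(CC(=O)Cl)c1cc(C(C)C)ccc1C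
F6 | step 7 | [3-(1,3-dioxolan-2-yl)-6-methyl-2-(2-methyl-1,3-dioxolan-2-yl)phenyl]zinc chloride | Cl[Zn]c1c(C)ccc(C2OCCO2)c1C1(C)OCCO1
F7 | step 7 | methyl 5-[3-(1,3-dioxolan-2-yl)-6-methyl-2-(2-methyl-1,3-dioxolan-2-yl)phenyl]-3-(5-isopropyl-2-methylphenyl)-5-oxopentanoate (racemic) | COC(=O)CC(CC(=O)c1c(C)ccc(C2OCCO2)c1C1(C)OCCO1)c1cc(C(C)C)ccc1C
F8 | step 13 | 1-[2-acetyl-3-(1,3-dioxolan-2-yl)-6-methylphenyl]-2-(7-isopropyl-1,4-dimethylazulen-3-yl)ethan-1-one | O=C(Cc1cc(C)c2cc(C(C)C)ccc(C)c1-2)c1c(C)ccc(C2OCCO2)c1C(C)=O
F9 | step 13 | 4-(1,3-dioxolan-2-yl)-2-(7-isopropyl-1,4-dimethylazulen-3-yl)-3,7-dimethyl-1H-inden-1-one | CC1=C(c2cc(C)c3cc(C(C)C)ccc(C)c2-3)C(=O)c2c(C)ccc(C3OCCO3)c21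
F10 | step 10 | 3-{2-[3-(1,3-dioxolan-2-yl)-6-methyl-2-(2-methyl-1,3-dioxolan-2-yl)phenyl]-2-oxoethyl}-7-isopropyl-4-methyl-2,3-dihydroazulen-1-yl trifluoromethanesulfonate (racemic) | O=S(=O)(OC1=C2C=C(C(C)C)C=CC(C)=C2C(CC(=O)c2c(C)ccc(C3OCCO3)c2C2(C)OCCO2)C1)C(F)(F)F
F11 | step 11 | 3-{2-[3-(1,3-dioxolan-2-yl)-6-methyl-2-(2-methyl-1,3-dioxolan-2-yl)phenyl]-2-oxoethyl}-7-isopropyl-1,4-dimethyl-3H-azulenium tetrafluoroborate (racemic) | CC1=CC(CC(=O)c2c(C)ccc(C3OCCO3)c2C2(C)OCCO2)C2=C(C)C=CC(C(C)C)=C[C+]12.F[B-](F)(F)F
F12 | step 6 | 2-(3-bromo-2-iodo-4-methylphenyl)-1,3-dioxolane | Cc1ccc(C2OCCO2)c(I)c1Br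
F13 | step 6 | 2-[3-bromo-2-(1-ethoxyvinyl)-4-methylphenyl]-1,3-dioxolane | CCOC(=C)c1c(Br)c(C)ccc1C1OCCO1
A1 | alternative 1 | guaiazulene (7-isopropyl-1,4-dimethylazulene) | Cc1ccc2c(C)ccc(C(C)C)cc1-2
A2 | alternative 1 | 3-(prop-1-ynyl)guaiazulene (7-isopropyl-1,4-dimethyl-3-(prop-1-yn-1-yl)azulene) | CC#Cc1cc(C)c2cc(C(C)C)ccc(C)c1-2
A3 | alternative 1 | 3-(dimethoxymethyl)-2-iodo-6-methylbenzaldehyde | COC(OC)c1ccc(C)c(C=O)c1I
A4 | alternative 1 | 4-(dimethoxymethyl)-2-(7-isopropyl-1,4-dimethylazulen-3-yl)-3,7-dimethyl-1H-inden-1-one | CC1=C(c2cc(C)c3cc(C(C)C)ccc(C)c2-3)C(=O)c2c(C)ccc(C(OC)OC)c21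
A5 | alternative 2 | 4-[3-(1,3-dioxolan-2-yl)-6-methyl-2-(2-methyl-1,3-dioxolan-2-yl)phenyl]-4-oxobutanal | O=CCCC(=O)c1c(C)ccc(C2OCCO2)c1C1(C)OCCO1
A6 | alternative 2 | (E)-1-[3-(1,3-dioxolan-2-yl)-6-methyl-2-(2-methyl-1,3-dioxolan-2-yl)phenyl]-4-(pyrrolidin-1-yl)but-3-en-1-one | O=C(C/C=C/N1CCCC1)c1c(C)ccc(C2OCCO2)c1C1(C)OCCO1
A7 | alternative 2 | 5-isopropyl-3,8-dimethyl-2H-cyclohepta[b]furan-2-one | O=C1OC2=C(C)C=CC(C(C)C)=CC2=C1C
A8 | alternative 2 | 1-[3-(1,3-dioxolan-2-yl)-6-methyl-2-(2-methyl-1,3-dioxolan-2-yl)phenyl]-2-(7-isopropyl-1,4-dimethylazulen-3-yl)ethan-1-one | O=C(Cc1cc(C)c2cc(C(C)C)ccc(C)c1-2)c1c(C)ccc(C2OCCO2)c1C1(C)OCCO1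
A9 | alternative 3 | (Z)-9,9-diethoxy-5-(7-isopropyl-1,4-dimethylazulen-3-yl)-6-methylnon-5-ene-2,7-diyn-4-one | CC#CC(=O)/C(c1cc(C)c2cc(C(C)C)ccc(C)c1-2)=C(/C)C#CC(OCC)OCC
A10 | alternative 3 | acetylene (ethyne) | C#C
A11 | alternative 3 | 4-(diethoxymethyl)-2-(7-isopropyl-1,4-dimethylazulen-3-yl)-3,7-dimethyl-1H-inden-1-one | CC1=C(c2cc(C)c3cc(C(C)C)ccc(C)c2-3)C(=O)c2c(C)ccc(C(OCC)OCC)c21
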